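## Structural features

The target is a 6,7-seco-kaurane-type C20 skeleton. Ring A is a 4,4-dimethylcyclohex-2-enone (C1 ketone, C2=C3, gem-dimethyl C4) carrying a hydroxymethyl group (C6) on C5, and its C10 is a quaternary spiro atom shared with a δ-lactone (C10–C20–O–C7(=O)–C8–C9). The lactone is cis-fused along C8–C9 to ring C (C8, C9, C11, C12, C13, C14). Ring D (C8, C14, C13, C16, C15) bridges C8 and C13 to give a bicyclo[3.2.1]octanone with the C15 ketone and an exo hydroxymethyl group (C17) on C16. The stereocentres C5, C10, C9 and C8 are contiguous and two of them (C10, C8) are quaternary; C8 is in addition a bridgehead that carries both the lactone carbonyl and the ketone. C13 and C16 complete the set of six. On ring A, C20 is cis and C9 trans to C6; on ring C, C7 and C10 are cis and the C15–C16 bridge lies on the other face. The fragile groups are the β-hydroxy ketone C15/C16/C17 (dehydration to the exocyclic enone, retro-aldol, epimerisation at C16) and the β-keto lactone at C8 (acyl cleavage by nucleophiles); the ring A enone, by contrast, cannot enolise because C10 and C4 are quaternary. The real difficulty is the C10–C9–C8 triad with its spiro and bridgehead quaternary carbons and the cis lactone fusion. The key step exploits three facts: C8 and C9 are the two atoms shared by the lactone and ring C, C8 carries two acyl carbons (C7, C15), and C11–C14 are bare carbons. The bonds C8–C14 and C9–C11 are therefore the retron of a [4+2] addition of a four-carbon diene across a C8=C9 alkylidene acetoacetate that is held inside the preformed spirolactone.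

## Logic of the disconnections

**22 to 20 (C16–C17, after removal of silicon from O6 in 21).** The β-hydroxy ketone is an aldol retron, so C17 is cut off as a one-carbon aldehyde. The gain is that the labile aldol unit is absent from every earlier intermediate. The forward step must attack the C15/C16 enolate of 20 from the exo face and must be run under kinetic control so that the aldolate neither reverts nor dehydrates.

**20 to 17 (C13–C16, via 19 and 18).** Cutting the bond between the acetyl methyl carbon and C13 opens ring D and reduces the bicyclo[3.2.1]octane to a monocyclic cyclohexene that bears an acetyl group on C8. The forward step must join C16 to C13 and not to C12 (five- against six-membered ring). It sets C13 necessarily, because the tether reaches only one face.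

**17 to 15 + 16 (C8–C14 and C9–C11; key disconnection).** Both bonds that join ring C to the C8–C9 edge of the lactone are cut at once, which removes ring C and the stereocentres C8 and C9 and leaves 15 with only C5 and C10. In one sentence, the route is the addition of 16 across the C8=C9 bond of spirolactone 15. The lactone is therefore not closed last by lactonisation, nor used as the tether of an intramolecular cycloaddition; it is the dienophile and the stereochemical template. The forward step needs the diene to add to the lactone face flanked by C1 and not to the face flanked by C5. The cis fusion is guaranteed by the ring-bound alkene.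

**15 to 12 + 13 (C8=C9 and O–C7, via 14).** The alkylidene acetoacetate is cut by a Knoevenagel transform and the ester by acyl transfer. 13 delivers C7, C8, C15 and C16 in the correct oxidation states. The forward step requires a C10 that bears a free hydroxymethyl arm (C20, cis to C6) and a formyl group (C9, trans to C6). Because C10 is quaternary, 12 and 15 can neither eliminate nor deconjugate.

**12 to 7 (C10–C9 and C10–C20, via 11, 10, 9, 8).** Both arms on C10 are cut as one-carbon aldehyde units. The order of introduction defines the configuration: the second arm enters trans to the C5 side chain, stays free and is oxidised to C9, whereas the first arm is silylated and becomes C20. The demand is face selectivity in the second aldol addition. It is softened by the fact that the two arms differ only in protection, so the C10 epimer of 10 can be brought to the same product.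

**7 to 2 + 3 (C5–C6, via 6, 5, 4) and 2 to 1.** C6 is cut off as an alkenyl group that is later cleaved to CH2OH. 2 is achiral with two homotopic enone units, so a catalytic enantioselective 1,4-addition sets C5, the only stereocentre set by a catalyst; all others are relayed from it. 2 comes from commercial 1 by dehydrogenation.

## Other disconnections considered

**Alternative 1:** The first plan that comes to mind cuts C8–C9 and C13–C14 and uses an ester-tethered intramolecular Diels–Alder reaction. The triene ester A1 has a C9=C11–C12=C13 diene on C10 and a 2-methylene-3-oxobutanoate dienophile on O20, and it would close the lactone and ring C together to give A2. It is not preferred for three reasons.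
- The alkene of A2 lies at C11=C12, so C13 is saturated and the C16 methyl has no π bond to attack. A C13 substituent would have to be carried on a (Z)-configured diene terminus to come out trans to C10.
- The cis fusion is not enforced; it depends on endo/exo competition across a flexible ester tether that must leave its preferred conformation.
- The doubly activated methylene dienophile of A1 is prone to self-condensation and must be generated in the flask, and the diene has to be installed by a separate olefination.

**Alternative 2:** This plan cuts C9–C10 and O20–C7. The spiro-epoxide A3 is opened reductively with Cp2TiCl (trivalent titanium) to a tertiary C10 radical, which adds to a cyclohexadiene carboxylate acceptor and lactonises to A4; acylation at C8 and closure of ring D follow. The radical should add trans to the C5 side chain, which is attractive, but the plan is weaker elsewhere.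
- A tertiary radical adds slowly to a β-substituted cyclic acrylate, and reduction of the radical by a second equivalent of Cp2TiCl competes.
- C9 is set in an intermolecular step without a clear bias.
- C1 must be masked as in A3, since an α,β-epoxy ketone would simply be reduced.
- C8 needs a further stereoselective C-acylation, which lengthens the route.

**Alternative 3:** This plan reconnects ring B, in imitation of the biogenesis. The intact tetracyclic diene-dione A5 (C6=C7) would be cleaved by ozonolysis; the C7 aldehyde would be captured by the C20 hydroxyl as a lactol and oxidised, and the C6 aldehyde reduced. It is not preferred because a fourth carbocycle, with its own ring-fusion and C20-oxidation problems, is built only to be broken. The two ends of the cleaved bond must also reach different oxidation states in the presence of two ketones and the β-hydroxy ketone, and ozone must distinguish C6=C7 from C2=C3.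

Key step: step 11

Remark: atoms carry the kaurane locants of the target (C1–C20) in every intermediate. Monomeric formaldehyde is taken as generated by cracking paraformaldehyde, and 1, 3, 13 and 16 are taken as commercial.

## Route

**Step 1**
Reactants: 1 4,4-dimethylcyclohex-2-en-1-one
Product: 2 4,4-dimethylcyclohexa-2,5-dien-1-one
Conditions: DDQ, dioxane, reflux
Reagents that add atoms: none
Why: Dehydrogenation of a 4,4-disubstituted cyclohexenone with DDQ (hydride abstraction from the enol, then proton loss); the quaternary C4 blocks aromatisation, so the cross-conjugated dienone is the end point.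

**Step 2**
Reactants: 2 4,4-dimethylcyclohexa-2,5-dien-1-one; 3 (E)-2-phenylethenylboronic acid
Product: 4 (R)-4,4-dimethyl-5-[(E)-2-phenylethenyl]cyclohex-2-en-1-one
Conditions: Rh(acac)(C2H4)2 (3 mol %), (R)-BINAP, dioxane/H2O (10:1), 100 °C, 2 in slight excess
Reagents that add atoms: (E)-2-phenylethenylboronic acid 3, OB(O)/C=C/c1ccccc1
Why: Hayashi–Miyaura reaction (rhodium–BINAP-catalysed enantioselective 1,4-addition of an alkenylboronic acid); the two enone units of 2 are homotopic, so face selection by the chiral monovalent rhodium complex sets C5, the styryl group being a masked C6. The (R)-ligand is chosen by analogy with the established sense for cyclohex-2-enone; the (S)-ligand would be used if the sense proved opposite.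

**Step 3**
Reactants: 4 (R)-4,4-dimethyl-5-[(E)-2-phenylethenyl]cyclohex-2-en-1-one
Product: 6 (S)-5-(hydroxymethyl)-4,4-dimethylcyclohex-2-en-1-one, via aldehyde 5 (not isolated)
Conditions: O3, CH2Cl2/MeOH, −78 °C; then NaBH4, −78 to −40 °C
Reagents that add atoms: ozone, [O-][O+]=O
Why: Ozonolysis with reductive work-up; the electron-rich styryl alkene should react before the electron-poor enone, and borohydride at low temperature reduces aldehyde 5 as it forms, much faster than the conjugated ketone, so that C5 (α to the formyl group) is not epimerised.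

**Step 4**
Reactants: 6 (S)-5-(hydroxymethyl)-4,4-dimethylcyclohex-2-en-1-one
Product: 7 (S)-5-{[tert-butyl(diphenyl)silyl]oxymethyl}-4,4-dimethylcyclohex-2-en-1-one
Conditions: TBDPSCl, imidazole, DMF, rt
Reagents that add atoms: tert-butyl(chloro)diphenylsilane, CC(C)(C)[Si](Cl)(c1ccccc1)c1ccccc1
Why: Imidazole-promoted silylation of a primary alcohol; the bulky silyl ether also enlarges the C5 side of ring A for the later face-selective steps.

**Step 5**
Reactants: 7 (S)-5-{[tert-butyl(diphenyl)silyl]oxymethyl}-4,4-dimethylcyclohex-2-en-1-one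
Product: 8 (5S,6R)-5-{[tert-butyl(diphenyl)silyl]oxymethyl}-6-(hydroxymethyl)-4,4-dimethylcyclohex-2-en-1-one
Conditions: LiN(i-Pr)2, THF, −78 °C; CH2O (gas); AcOH, −78 °C
Reagents that add atoms: formaldehyde, C=O
Why: Kinetic α′-deprotonation of the enone (C4 is quaternary, so no γ-deprotonation) and enolate aldol addition to formaldehyde; the new C10 centre, expected trans to the C5 side chain, is of no consequence because it is enolised again in step 7.

**Step 6**
Reactants: 8 (5S,6R)-5-{[tert-butyl(diphenyl)silyl]oxymethyl}-6-(hydroxymethyl)-4,4-dimethylcyclohex-2-en-1-one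
Product: 9 (5S,6R)-5-{[tert-butyl(diphenyl)silyl]oxymethyl}-4,4-dimethyl-6-[(triethylsilyl)oxymethyl]cyclohex-2-en-1-one
Conditions: TESCl, imidazole, CH2Cl2, 0 °C
Reagents that add atoms: chlorotriethylsilane, CC[Si](Cl)(CC)CC
Why: Silylation of the primary alcohol with a group that can later be removed in the presence of the tert-butyldiphenylsilyl ether; this arm becomes C20.

**Step 7**
Reactants: 9 (5S,6R)-5-{[tert-butyl(diphenyl)silyl]oxymethyl}-4,4-dimethyl-6-[(triethylsilyl)oxymethyl]cyclohex-2-en-1-one
Product: 10 (5R,6R)-5-{[tert-butyl(diphenyl)silyl]oxymethyl}-6-(hydroxymethyl)-4,4-dimethyl-6-[(triethylsilyl)oxymethyl]cyclohex-2-en-1-one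
Conditions: LiN(i-Pr)2, THF, −78 to −40 °C; CH2O (gas), −78 °C; AcOH, −78 °C
Reagents that add atoms: formaldehyde, C=O
Why: Second enolate aldol addition to formaldehyde, which creates the quaternary C10; the electrophile should enter anti to the C5 side chain, so the new CH2OH (future C9) is trans and the silylated arm (future C20) cis to C6. The cold acidic quench prevents retro-aldol cleavage.

**Step 8**
Reactants: 10 (5R,6R)-5-{[tert-butyl(diphenyl)silyl]oxymethyl}-6-(hydroxymethyl)-4,4-dimethyl-6-[(triethylsilyl)oxymethyl]cyclohex-2-en-1-one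
Product: 11 (1S,6R)-6-{[tert-butyl(diphenyl)silyl]oxymethyl}-5,5-dimethyl-2-oxo-1-[(triethylsilyl)oxymethyl]cyclohex-3-ene-1-carbaldehyde
Conditions: Dess–Martin periodinane, pyridine, CH2Cl2, 0 °C to rt
Reagents that add atoms: none
Why: Dess–Martin oxidation of the neopentyl primary alcohol; the resulting β-keto aldehyde cannot enolise because C10 is quaternary.

**Step 9**
Reactants: 11 (1S,6R)-6-{[tert-butyl(diphenyl)silyl]oxymethyl}-5,5-dimethyl-2-oxo-1-[(triethylsilyl)oxymethyl]cyclohex-3-ene-1-carbaldehyde
Product: 12 (1S,6R)-6-{[tert-butyl(diphenyl)silyl]oxymethyl}-1-(hydroxymethyl)-5,5-dimethyl-2-oxocyclohex-3-ene-1-carbaldehyde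
Conditions: AcOH/THF/H2O (3:1:1), rt; used at once
Reagents that add atoms: none
Why: Mild acid solvolysis of the triethylsilyl ether, which the tert-butyldiphenylsilyl ether survives; base is avoided because 12 can lose formaldehyde by retro-aldol cleavage.

**Step 10**
Reactants: 12 (1S,6R)-6-{[tert-butyl(diphenyl)silyl]oxymethyl}-1-(hydroxymethyl)-5,5-dimethyl-2-oxocyclohex-3-ene-1-carbaldehyde; 13 2,2,6-trimethyl-4H-1,3-dioxin-4-one
Product: 15 (6S,11R)-4-acetyl-11-{[tert-butyl(diphenyl)silyl]oxymethyl}-10,10-dimethyl-2-oxaspiro[5.5]undeca-4,8-diene-3,7-dione, via acetoacetate 14 (not isolated)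
Conditions: 13 (1.5 equiv), toluene, 110 °C; then ethylenediammonium diacetate (10 mol %), 60 °C
Reagents that add atoms: 2,2,6-trimethyl-4H-1,3-dioxin-4-one 13, CC1=CC(=O)OC(C)(C)O1
Why: Thermal retro-[4+2] of 13 gives acetylketene, which acylates the primary alcohol to acetoacetate 14; an intramolecular Knoevenagel condensation (six-membered ring, ammonium carboxylate catalysis) then closes the unsaturated lactone. No stereocentre is formed, and the quaternary C10 excludes elimination and deconjugation.

**Step 11**
Reactants: 15 (6S,11R)-4-acetyl-11-{[tert-butyl(diphenyl)silyl]oxymethyl}-10,10-dimethyl-2-oxaspiro[5.5]undeca-4,8-diene-3,7-dione; 16 buta-1,3-diene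
Product: 17 (5R,8S,9S,10S)-6-[tert-butyl(diphenyl)silyl]oxy-1,15-dioxo-17-nor-6,7:13,16-disecokaura-2,12-dien-7,20-olide (cis-fused lactone/cyclohexene, acetyl group on C8)
Conditions: 16 (excess), ZnCl2 (1.5 equiv), Et2O/CH2Cl2, 0 °C to rt, sealed tube
Reagents that add atoms: buta-1,3-diene 16, C=CC=C
Why: Lewis-acid-promoted Diels–Alder reaction of an alkylidene 1,3-dicarbonyl compound; the closest known type is the zinc- or tin-halide-promoted cycloaddition of simple dienes to 2-acyl- and 2-alkoxycarbonyl-cyclohex-2-enones that bear a quaternary γ-carbon. ZnCl2 chelates the lactone and acetyl oxygens, which lowers the LUMO of C8=C9 and holds the acetyl carbonyl s-trans to the alkene, so the competing 1-oxadiene (hetero-Diels–Alder) mode is shut off. Ring C closes by a concerted, suprafacial [4+2] addition in which C9–C11 and C8–C14 form together. Because C8=C9 is held (Z) inside the lactone, C8 and C9 must emerge with a cis lactone/ring C fusion, that is, C7 and C10 cis on ring C and the acetyl group on the opposite face. The absolute sense at both centres is relayed from C10: the diene should add to the lactone face flanked by the planar C1 carbonyl and not to the face flanked by C5, which carries the silyloxymethyl group and abuts the gem-dimethyl carbon. The diene is symmetric, so no regiochemical or endo/exo question arises, and the adduct places C12=C13 exactly 1,3 to C8, where the acetyl methyl group can reach it in step 12. The selectivities needed are therefore π-facial, secured by the spiro centre, and chemoselectivity over the ring A enone, which is a much poorer dienophile (singly activated and hindered by C4).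

**Step 12**
Reactants: 17 (5R,8S,9S,10S)-6-[tert-butyl(diphenyl)silyl]oxy-1,15-dioxo-17-nor-6,7:13,16-disecokaura-2,12-dien-7,20-olide
Product: 19 (5R,8S,9S,10S,13R)-6-[tert-butyl(diphenyl)silyl]oxy-1,15-dioxo-17-nor-6,7-secokaura-2,11-dien-7,20-olide, via silyl enol ether 18 (not isolated)
Conditions: TMSOTf, Et3N, CH2Cl2, 0 °C; solvent exchange; Pd(OAc)2 (1.1 equiv), MeCN, rt
Reagents that add atoms: none
Why: Soft enolisation gives the only possible silyl enol ether (C8 is quaternary, ring A cannot enolise); Saegusa–Ito-type oxidative cyclisation of the silyl enol ether of an alkenyl methyl ketone follows, in which the divalent palladium enolate adds 5-exo across C12=C13 on the only face the tether reaches, setting C13. β-Hydride elimination can go only towards C11 because C13 is a bridgehead, which gives the C11=C12 alkene and zerovalent palladium.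

**Step 13**
Reactants: 19 (5R,8S,9S,10S,13R)-6-[tert-butyl(diphenyl)silyl]oxy-1,15-dioxo-17-nor-6,7-secokaura-2,11-dien-7,20-olide
Product: 20 (5R,8S,9S,10S,13R)-6-[tert-butyl(diphenyl)silyl]oxy-1,15-dioxo-17-nor-6,7-secokaur-2-en-7,20-olide
Conditions: H2 (1 atm), RhCl(PPh3)3 (10 mol %), benzene/EtOH, rt
Reagents that add atoms: none
Why: Homogeneous hydrogenation with RhCl(PPh3)3, which reduces the accessible, non-conjugated cis-disubstituted C11=C12 bond and should leave the conjugated, neopentyl-flanked C2=C3 enone untouched; no stereocentre is formed.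

**Step 14**
Reactants: 20 (5R,8S,9S,10S,13R)-6-[tert-butyl(diphenyl)silyl]oxy-1,15-dioxo-17-nor-6,7-secokaur-2-en-7,20-olide
Product: 21 (5R,8S,9S,10S,13R,16R)-6-[tert-butyl(diphenyl)silyl]oxy-17-hydroxy-1,15-dioxo-6,7-secokaur-2-en-7,20-olide
Conditions: LiN(SiMe3)2 (1.1 equiv), THF, −78 °C; CH2O (gas); AcOH, −78 °C
Reagents that add atoms: formaldehyde, C=O
Why: Kinetic lithium enolate formation (only C16 carries α-hydrogens) and aldol addition to formaldehyde; attack on the exo face of the bicyclo[3.2.1]octanone enolate, away from the C11–C12 bridge, gives the exo hydroxymethyl group (16R), which is also the less hindered epimer.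

**Step 15**
Reactants: 21 (5R,8S,9S,10S,13R,16R)-6-[tert-butyl(diphenyl)silyl]oxy-17-hydroxy-1,15-dioxo-6,7-secokaur-2-en-7,20-olide
Product: 22 (5R,8S,9S,10S,13R,16R)-6,17-dihydroxy-1,15-dioxo-6,7-secokaur-2-en-7,20-olide (target)
Conditions: HF·pyridine, pyridine, THF, 0 °C to rt
Reagents that add atoms: none
Why: Desilylation under buffered, weakly acidic fluoride conditions, which avoids the base-induced retro-aldol cleavage, dehydration and C16 epimerisation open to the β-hydroxy ketone.

## Compound list

1 | 4,4-dimethylcyclohex-2-en-1-one | CC1(C)CCC(=O)C=C1 | starting material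
2 | 4,4-dimethylcyclohexa-2,5-dien-1-one | CC1(C)C=CC(=O)C=C1 | intermediate
3 | (E)-2-phenylethenylboronic acid | OB(O)/C=C/c1ccccc1 | starting material
4 | (R)-4,4-dimethyl-5-[(E)-2-phenylethenyl]cyclohex-2-en-1-one | CC1(C)C=CC(=O)C[C@@H]1/C=C/c1ccccc1 | intermediate
5 | (S)-2,2-dimethyl-5-oxocyclohex-3-ene-1-carbaldehyde | CC1(C)C=CC(=O)C[C@@H]1C=O | intermediate (not isolated)
6 | (S)-5-(hydroxymethyl)-4,4-dimethylcyclohex-2-en-1-one | CC1(C)C=CC(=O)C[C@@H]1CO | intermediate
7 | (S)-5-{[tert-butyl(diphenyl)silyl]oxymethyl}-4,4-dimethylcyclohex-2-en-1-one | CC1(C)C=CC(=O)C[C@@H]1CO[Si](c1ccccc1)(c1ccccc1)C(C)(C)C | intermediate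
8 | (5S,6R)-5-{[tert-butyl(diphenyl)silyl]oxymethyl}-6-(hydroxymethyl)-4,4-dimethylcyclohex-2-en-1-one | CC1(C)C=CC(=O)[C@@H](CO)[C@@H]1CO[Si](c1ccccc1)(c1ccccc1)C(C)(C)C | intermediate
9 | (5S,6R)-5-{[tert-butyl(diphenyl)silyl]oxymethyl}-4,4-dimethyl-6-[(triethylsilyl)oxymethyl]cyclohex-2-en-1-one | CC1(C)C=CC(=O)[C@@H](CO[Si](CC)(CC)CC)[C@@H]1CO[Si](c1ccccc1)(c1ccccc1)C(C)(C)C | intermediate
10 | (5R,6R)-5-{[tert-butyl(diphenyl)silyl]oxymethyl}-6-(hydroxymethyl)-4,4-dimethyl-6-[(triethylsilyl)oxymethyl]cyclohex-2-en-1-one (CH2OH trans, CH2OSiEt3 cis to the C5 side chain) | CC1(C)C=CC(=O)[C@](CO)(CO[Si](CC)(CC)CC)[C@@H]1CO[Si](c1ccccc1)(c1ccccc1)C(C)(C)C | intermediate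
11 | (1S,6R)-6-{[tert-butyl(diphenyl)silyl]oxymethyl}-5,5-dimethyl-2-oxo-1-[(triethylsilyl)oxymethyl]cyclohex-3-ene-1-carbaldehyde | CC1(C)C=CC(=O)[C@](C=O)(CO[Si](CC)(CC)CC)[C@@H]1CO[Si](c1ccccc1)(c1ccccc1)C(C)(C)C | intermediate
12 | (1S,6R)-6-{[tert-butyl(diphenyl)silyl]oxymethyl}-1-(hydroxymethyl)-5,5-dimethyl-2-oxocyclohex-3-ene-1-carbaldehyde | CC1(C)C=CC(=O)[C@](C=O)(CO)[C@@H]1CO[Si](c1ccccc1)(c1ccccc1)C(C)(C)C | intermediate
13 | 2,2,6-trimethyl-4H-1,3-dioxin-4-one | CC1=CC(=O)OC(C)(C)O1 | starting material
14 | [(1S,6R)-6-{[tert-butyl(diphenyl)silyl]oxymethyl}-1-formyl-5,5-dimethyl-2-oxocyclohex-3-en-1-yl]methyl 3-oxobutanoate | CC1(C)C=CC(=O)[C@](C=O)(COC(=O)CC(C)=O)[C@@H]1CO[Si](c1ccccc1)(c1ccccc1)C(C)(C)C | intermediate (not isolated)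
15 | (6S,11R)-4-acetyl-11-{[tert-butyl(diphenyl)silyl]oxymethyl}-10,10-dimethyl-2-oxaspiro[5.5]undeca-4,8-diene-3,7-dione (kaurane locants: 5R,10S; C8=C9) | CC1(C)C=CC(=O)[C@]2(COC(=O)C(C(C)=O)=C2)[C@@H]1CO[Si](c1ccccc1)(c1ccccc1)C(C)(C)C | intermediate
16 | buta-1,3-diene | C=CC=C | starting material
17 | (5R,8S,9S,10S)-6-[tert-butyl(diphenyl)silyl]oxy-1,15-dioxo-17-nor-6,7:13,16-disecokaura-2,12-dien-7,20-olide | CC1(C)C=CC(=O)[C@]2(COC(=O)[C@@]3(C(C)=O)CC=CC[C@H]32)[C@@H]1CO[Si](c1ccccc1)(c1ccccc1)C(C)(C)C | intermediate
18 | (5R,8S,9S,10S)-6-[tert-butyl(diphenyl)silyl]oxy-15-(trimethylsilyloxy)-1-oxo-17-nor-6,7:13,16-disecokaura-2,12,15-trien-7,20-olide | CC1(C)C=CC(=O)[C@]2(COC(=O)[C@@]3(C(=C)O[Si](C)(C)C)CC=CC[C@H]32)[C@@H]1CO[Si](c1ccccc1)(c1ccccc1)C(C)(C)C | intermediate (not isolated)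
19 | (5R,8S,9S,10S,13R)-6-[tert-butyl(diphenyl)silyl]oxy-1,15-dioxo-17-nor-6,7-secokaura-2,11-dien-7,20-olide | CC1(C)C=CC(=O)[C@]2(COC(=O)[C@@]34C[C@@H](C=C[C@H]32)CC4=O)[C@@H]1CO[Si](c1ccccc1)(c1ccccc1)C(C)(C)C | intermediate
20 | (5R,8S,9S,10S,13R)-6-[tert-butyl(diphenyl)silyl]oxy-1,15-dioxo-17-nor-6,7-secokaur-2-en-7,20-olide | CC1(C)C=CC(=O)[C@]2(COC(=O)[C@@]34C[C@@H](CC[C@H]32)CC4=O)[C@@H]1CO[Si](c1ccccc1)(c1ccccc1)C(C)(C)C | intermediate
21 | (5R,8S,9S,10S,13R,16R)-6-[tert-butyl(diphenyl)silyl]oxy-17-hydroxy-1,15-dioxo-6,7-secokaur-2-en-7,20-olide | CC1(C)C=CC(=O)[C@]2(COC(=O)[C@@]34C[C@@H](CC[C@H]32)[C@H](CO)C4=O)[C@@H]1CO[Si](c1ccccc1)(c1ccccc1)C(C)(C)C | intermediate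
22 | (5R,8S,9S,10S,13R,16R)-6,17-dihydroxy-1,15-dioxo-6,7-secokaur-2-en-7,20-olide | CC1(C)C=CC(=O)[C@]2(COC(=O)[C@@]34C[C@@H](CC[C@H]32)[C@H](CO)C4=O)[C@@H]1CO | target

## Step count and least certain steps

Total step count: 15. Longest linear sequence: 15 steps (1 to 22); 3, 13 and 16 enter as purchased reagents.

**Step 11 (key step).** What may go wrong is insufficient discrimination between the two faces of the C8=C9 bond, since the C1 carbonyl flank and the C5 methine flank differ more in shape than in size. Slow cycloaddition at the neopentyl C9 is a second risk, because it gives the Lewis acid time to cleave a silyl ether or oligomerise the diene. Fallback: it sets out from 15 and uses the far more nucleophilic 2-(trimethylsilyloxy)buta-1,3-diene, either thermally in toluene without a Lewis acid or, if the substrate's face preference proves weak, under control of Cu(OTf)2 with a chiral bis(oxazoline) ligand, for which the chelating 1,3-dicarbonyl unit is the normal binding site. The nucleophilic diene terminus bonds to C9, so the regiodefined silyl enol ether F1 carries its oxygen on C12. CsF and PhNTf2 convert it into the enol triflate F2, and palladium-catalysed formate reduction (Pd(OAc)2, PPh3, Bu3N, HCO2H, DMF) removes the oxygen and comes back to the route at 17.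

**Step 2.** What may go wrong is low turnover at the β-carbon next to the quaternary C4, with protodeboronation of 3 outrunning addition, and a second addition to the remaining enone of 4. Fallback: it sets out from 2 and gives up catalytic enantiocontrol in favour of resolution. Copper-catalysed conjugate addition of vinylmagnesium bromide (CuI, THF, −40 °C) gives the racemic vinyl enone F3. Ozonolysis with borohydride work-up as in step 3 gives the racemic alcohol F4, and silylation as in step 4 gives the racemic silyl ether F5. F5 is UV-active and is resolved by preparative chromatography on a chiral stationary phase; the (S)-enantiomer is 7, where the route is rejoined.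

**Step 7.** What may go wrong is poor face selectivity in the attack of formaldehyde on the tetrasubstituted C10 enolate, because the vicinal C5 side chain and the 1,3-related axial methyl group on C4 shield opposite faces. β-Elimination of silanolate from the enolate is a second risk. Fallback: the two arms on C10 differ only in protection, so the C10 epimer is not lost. It sets out from 9, whose aldol addition then delivers the epimeric alcohol F6 (free hydroxyl on the arm cis to C6). F6 is acylated with 13 (toluene, 110 °C) to the acetoacetate F7, the triethylsilyl group is removed with aqueous acetic acid to give the alcohol F8, and oxidation (TEMPO, PhI(OAc)2) gives 14, which condenses to 15 under the conditions of step 10.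

**Step 12.** What may go wrong is attack of the palladium enolate at C12 instead of C13 (six- instead of five-membered ring, giving a bicyclo[2.2.2]octanone), or protodesilylation back to 17 before cyclisation. Fallback: it sets out from 17 and closes ring D with a carbenoid, whose regiochemistry is fixed by ring size. Trifluoroacetylation of the methyl ketone (LiN(SiMe3)2, CF3CO2CH2CF3) gives the diketone F9, which is not isolated, and diazo transfer (MsN3, Et3N) gives the diazoketone F10. Rh2(OAc)4 effects intramolecular cyclopropanation of C12=C13 to the cyclopropyl ketone F11. SmI2 (divalent samarium; THF, MeOH, −78 °C) then cleaves the cyclopropane bond external to the cyclopentanone (C16–C12, the one aligned with the carbonyl π system) and returns to the route at 20, so that step 13 is not needed.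

**Step 14.** What may go wrong is reversal of the aldol addition or dehydration of the lithium aldolate to the exocyclic enone on warming, and acyl transfer from O20 to the new alkoxide. Fallback: it sets out from 20 and replaces the reversible aldol addition by an irreversible alkylation. The same lithium enolate is alkylated with benzyl chloromethyl ether from the exo face to give the benzyl ether F12, and BCl3·SMe2 (CH2Cl2, −78 to 0 °C) cleaves the benzyl ether to come back at 21.

## Further compounds

F1 | step 11 | silyl enol ether cycloadduct: 17 with a trimethylsilyloxy group on C12 (C12=C13) | CC1(C)C=CC(=O)[C@]2(COC(=O)[C@@]3(C(C)=O)CC=C(O[Si](C)(C)C)C[C@H]32)[C@@H]1CO[Si](c1ccccc1)(c1ccccc1)C(C)(C)C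
F2 | step 11 | enol triflate: 17 with a trifluoromethanesulfonyloxy group on C12 (C12=C13) | CC1(C)C=CC(=O)[C@]2(COC(=O)[C@@]3(C(C)=O)CC=C(OS(=O)(=O)C(F)(F)F)C[C@H]32)[C@@H]1CO[Si](c1ccccc1)(c1ccccc1)C(C)(C)C
F3 | step 2 | racemic 5-ethenyl-4,4-dimethylcyclohex-2-en-1-one | CC1(C)C=CC(=O)CC1C=C
F4 | step 2 | racemic 5-(hydroxymethyl)-4,4-dimethylcyclohex-2-en-1-one | CC1(C)C=CC(=O)CC1CO
F5 | step 2 | racemic 5-{[tert-butyl(diphenyl)silyl]oxymethyl}-4,4-dimethylcyclohex-2-en-1-one | CC1(C)C=CC(=O)CC1CO[Si](c1ccccc1)(c1ccccc1)C(C)(C)C
F6 | step 7 | (5R,6S)-5-{[tert-butyl(diphenyl)silyl]oxymethyl}-6-(hydroxymethyl)-4,4-dimethyl-6-[(triethylsilyl)oxymethyl]cyclohex-2-en-1-one (C10 epimer of 10; CH2OH cis to the C5 side chain) | CC1(C)C=CC(=O)[C@@](CO)(CO[Si](CC)(CC)CC)[C@@H]1CO[Si](c1ccccc1)(c1ccccc1)C(C)(C)C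
F7 | step 7 | acetoacetate of F6 (3-oxobutanoyloxymethyl arm cis, triethylsilyloxymethyl arm trans to the C5 side chain) | CC1(C)C=CC(=O)[C@](CO[Si](CC)(CC)CC)(COC(=O)CC(C)=O)[C@@H]1CO[Si](c1ccccc1)(c1ccccc1)C(C)(C)C
F8 | step 7 | hydroxy acetoacetate (hydroxymethyl arm trans, 3-oxobutanoyloxymethyl arm cis to the C5 side chain) | CC1(C)C=CC(=O)[C@](CO)(COC(=O)CC(C)=O)[C@@H]1CO[Si](c1ccccc1)(c1ccccc1)C(C)(C)C
F9 | step 12 | trifluoroacetyl diketone: 17 with C16 acylated by a trifluoroacetyl group | CC1(C)C=CC(=O)[C@]2(COC(=O)[C@@]3(C(=O)CC(=O)C(F)(F)F)CC=CC[C@H]32)[C@@H]1CO[Si](c1ccccc1)(c1ccccc1)C(C)(C)C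
F10 | step 12 | diazoketone: 17 with a diazo group on C16 | CC1(C)C=CC(=O)[C@]2(COC(=O)[C@@]3(C(=O)C=[N+]=[N-])CC=CC[C@H]32)[C@@H]1CO[Si](c1ccccc1)(c1ccccc1)C(C)(C)C
F11 | step 12 | cyclopropyl ketone: 20 with an additional C12–C16 bond (cyclopropane C12, C13, C16 on the face of the C15 bridge) | CC1(C)C=CC(=O)[C@]2(COC(=O)[C@@]34C[C@@H]([C@H]5C[C@H]32)[C@@H]5C4=O)[C@@H]1CO[Si](c1ccccc1)(c1ccccc1)C(C)(C)C
F12 | step 14 | 17-O-benzyl ether of 21 | CC1(C)C=CC(=O)[C@]2(COC(=O)[C@@]34C[C@@H](CC[C@H]32)[C@H](COCc5ccccc5)C4=O)[C@@H]1CO[Si](c1ccccc1)(c1ccccc1)C(C)(C)C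
A1 | alternative 1 | triene ester: ring A ketone with a (E)-buta-1,3-dienyl group and a (2-methylene-3-oxobutanoyl)oxymethyl group on C10 | CC1(C)C=CC(=O)[C@](/C=C/C=C)(COC(=O)C(=C)C(C)=O)[C@@H]1CO[Si](c1ccccc1)(c1ccccc1)C(C)(C)C
A2 | alternative 1 | intramolecular cycloadduct: isomer of 17 with the ring C alkene at C11=C12 | CC1(C)C=CC(=O)[C@]2(COC(=O)[C@@]3(C(C)=O)CCC=C[C@H]32)[C@@H]1CO[Si](c1ccccc1)(c1ccccc1)C(C)(C)C
A3 | alternative 2 | spiro-epoxide (C10–C20 oxirane; C1 as ethylene ketal; either C10 epimer, drawn as one) | CC1(C)C=CC2(OCCO2)[C@@]3(CO3)[C@@H]1CO[Si](c1ccccc1)(c1ccccc1)C(C)(C)C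
A4 | alternative 2 | spirolactone with ring C (C12=C13) and hydrogen on C8; C1 as ethylene ketal | CC1(C)C=CC2(OCCO2)[C@]3(COC(=O)[C@H]4CC=CC[C@H]43)[C@@H]1CO[Si](c1ccccc1)(c1ccccc1)C(C)(C)C
A5 | alternative 3 | 17,20-dihydroxykaura-2,6-diene-1,15-dione with the configuration of 22 (ring B intact, C6=C7) | CC1(C)C=CC(=O)[C@]2(CO)[C@@H]1C=C[C@@]34C[C@@H](CC[C@H]32)[C@H](CO)C4=O
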